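**Retrosynthetic overview**

- The strategy rests on one feature: ring A carbons C5, C6, C7 and C8 carry O, OMe, O and prenyl, which is the C1–C4 pattern of methyl 2-methoxy-4-prenylacetoacetate, and C4a=C8a is the enone double bond of a ring C 2,3-dihydropyran-4-one that already holds O1, C2 and C3.
- Key disconnection: C8–C8a and C5–C4a. Bis(silyloxy)diene 20 adds to the 5-sulfinyl dihydropyranone 11, and the adduct aromatises by loss of benzenesulfenic acid and methanol.
- Ring C is made first: enantioselective hetero-Diels–Alder reaction of aldehyde 2 sets C2, a trans-selective hydroxylation sets C3, then C5 is sulfenylated and oxidised.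
- Diene 20 comes from methyl methoxyacetate by acetylation, γ-prenylation and two silylations.
- Ring order: ring B (bought), ring C, ring A; one global desilylation ends the route.

Key step: step 11

Remark (design assumptions): a 5-halogen on the dihydropyranone was set aside because in the cis adduct it would sit next to a non-acidic C8a–H and could not leave by anti-elimination, so a 5-phenylsulfinyl group (activating, lost by syn-elimination) is used; all masked hydroxyls are TBS ethers so one fluoride step finishes the route; C3 is oxygenated under kinetic control because base equilibration would open ring C.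

**Route**

Step 1
Reactants: 1 2,5-dihydroxybenzaldehyde
Product: 2 2,5-bis(tert-butyldimethylsilyloxy)benzaldehyde
Conditions: TBSCl (2.4 equiv), imidazole, DMF, rt
Reagents that add atoms: tert-butyldimethylsilyl chloride, CC(C)(C)[Si](C)(C)Cl
Why: Imidazole-promoted O-silylation masks both phenols as ethers that should tolerate Lewis acid, amide base, sulfenyl chloride and peracid and fall together in the last step.

Step 2
Reactants: 2 2,5-bis(tert-butyldimethylsilyloxy)benzaldehyde; 3 (E)-1-methoxy-3-(trimethylsilyloxy)buta-1,3-diene (Danishefsky's diene)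
Product: 5 (S)-2-[2,5-bis(tert-butyldimethylsilyloxy)phenyl]-2,3-dihydro-4H-pyran-4-one, via Mukaiyama aldol adduct 4 (not isolated)
Conditions: Ti(OiPr)4 (10 mol%), (S)-BINOL (20 mol%), 4 Å MS, Et2O, −20 °C; then TFA, CH2Cl2, 0 °C
Reagents that add atoms: none
Why: BINOL–titanium catalysed hetero-Diels–Alder reaction (enantioselective Mukaiyama aldol addition, then acid-induced ring closure with loss of methanol), in which the chiral titanium complex blocks one aldehyde face and so sets C2; (S)-BINOL is chosen by analogy with benzaldehyde to give the 2S enantiomer, and the sense is to be confirmed on the first batch.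

Step 3
Reactants: 5 (S)-2-[2,5-bis(tert-butyldimethylsilyloxy)phenyl]-2,3-dihydro-4H-pyran-4-one
Product: 7 (2R,3R)-2-[2,5-bis(tert-butyldimethylsilyloxy)phenyl]-3-hydroxy-2,3-dihydro-4H-pyran-4-one, via sodium enolate 6 (not isolated)
Conditions: NaN(SiMe3)2, THF, −78 °C; then 2-(phenylsulfonyl)-3-phenyloxaziridine, −78 °C; aq. NH4Cl
Reagents that add atoms: 2-(phenylsulfonyl)-3-phenyloxaziridine (Davis oxaziridine), O=S(=O)(c1ccccc1)N1OC1c1ccccc1
Why: Kinetic deprotonation at C3, the only enolisable position, and Davis oxaziridine hydroxylation of the enolate on the face opposite the C2 aryl group should give the trans (3R) alcohol, the low temperature keeping the enolate from expelling the ring oxygen; C2 is unchanged in space and is now called R only because C3 outranks the aryl group.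

Step 4
Reactants: 7 (2R,3R)-2-[2,5-bis(tert-butyldimethylsilyloxy)phenyl]-3-hydroxy-2,3-dihydro-4H-pyran-4-one
Product: 8 (2R,3R)-2-[2,5-bis(tert-butyldimethylsilyloxy)phenyl]-3-(tert-butyldimethylsilyloxy)-2,3-dihydro-4H-pyran-4-one
Conditions: TBSOTf, 2,6-lutidine, CH2Cl2, −78 °C
Reagents that add atoms: tert-butyldimethylsilyl triflate, CC(C)(C)[Si](C)(C)OS(=O)(=O)C(F)(F)F
Why: Silyl triflate silylation of the hindered secondary alcohol with a non-enolising base, so the C3 centre next to the ketone should not epimerise.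

Step 5
Reactants: 8 (2R,3R)-2-[2,5-bis(tert-butyldimethylsilyloxy)phenyl]-3-(tert-butyldimethylsilyloxy)-2,3-dihydro-4H-pyran-4-one
Product: 10 (2R,3R)-2-[2,5-bis(tert-butyldimethylsilyloxy)phenyl]-3-(tert-butyldimethylsilyloxy)-5-(phenylthio)-2,3-dihydro-4H-pyran-4-one, via chloro sulfide adduct 9 (not isolated)
Conditions: PhSH, N-chlorosuccinimide, CH2Cl2, 0 °C (gives PhSCl); then 8, −78 °C; then Et3N, −78 → 0 °C
Reagents that add atoms: thiophenol, Sc1ccccc1
Why: Electrophilic sulfenylation of the enol ether C5=C6 bond by benzenesulfenyl chloride (sulfur to the nucleophilic C5, chloride to C6) followed by base-induced loss of HCl through the acidic C5–H, the addition–elimination route to α-sulfenyl β-oxy enones.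

Step 6
Reactants: 10 (2R,3R)-2-[2,5-bis(tert-butyldimethylsilyloxy)phenyl]-3-(tert-butyldimethylsilyloxy)-5-(phenylthio)-2,3-dihydro-4H-pyran-4-one
Product: 11 (2R,3R)-2-[2,5-bis(tert-butyldimethylsilyloxy)phenyl]-3-(tert-butyldimethylsilyloxy)-5-(phenylsulfinyl)-2,3-dihydro-4H-pyran-4-one (both epimers at sulfur, used together)
Conditions: mCPBA (1.0 equiv), CH2Cl2, −78 → −40 °C
Reagents that add atoms: 3-chloroperoxybenzoic acid, O=C(OO)c1cccc(Cl)c1
Why: Peracid oxidation of the sulfide is far faster than attack on the electron-poor enone or the silylated arene and should stop at the sulfoxide with one equivalent at low temperature; the sulfur centre forms without control and does not matter because sulfur is lost in step 11.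

Step 7
Reactants: 12 methyl methoxyacetate
Product: 14 methyl 2-methoxy-3-oxobutanoate, via lithium enolate 13 (not isolated)
Conditions: LiN(iPr)2, THF, −78 °C; then 1-acetylimidazole (0.5 equiv), −78 → −20 °C; aq. NH4Cl
Reagents that add atoms: 1-acetylimidazole, CC(=O)n1ccnc1
Why: Crossed Claisen acylation of the chelated ester enolate by an N-acylimidazole, the second equivalent of enolate taking up the acidic proton of the β-keto ester formed.

Step 8
Reactants: 14 methyl 2-methoxy-3-oxobutanoate; 15 1-bromo-3-methylbut-2-ene (prenyl bromide)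
Product: 17 methyl 2-methoxy-7-methyl-3-oxooct-6-enoate, via dianion 16 (not isolated)
Conditions: LiN(iPr)2 (2.1 equiv), THF, −78 → 0 °C; then 15, 0 °C
Reagents that add atoms: none
Why: Huckin–Weiler alkylation, in which the β-keto ester dianion reacts by SN2 displacement at its more basic terminal carbon (C4), while C2 stays protected as the stabilised enolate.

Step 9
Reactants: 17 methyl 2-methoxy-7-methyl-3-oxooct-6-enoate
Product: 18 methyl 2-methoxy-7-methyl-3-(trimethylsilyloxy)octa-2,6-dienoate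
Conditions: TMSCl, Et3N, toluene, rt
Reagents that add atoms: chlorotrimethylsilane, C[Si](C)(C)Cl
Why: O-Silylation of the β-keto ester enol under amine base gives the 3-silyloxy enoate, the first half of the standard preparation of 1,3-bis(silyloxy)dienes.

Step 10
Reactants: 18 methyl 2-methoxy-7-methyl-3-(trimethylsilyloxy)octa-2,6-dienoate
Product: 20 1,2-dimethoxy-7-methyl-1,3-bis(trimethylsilyloxy)octa-1,3,6-triene, via lithium dienolate 19 (not isolated)
Conditions: LiN(iPr)2, THF, −78 °C; then TMSCl, −78 °C → rt; filtration under argon, used crude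
Reagents that add atoms: chlorotrimethylsilane, C[Si](C)(C)Cl
Why: γ-Deprotonation of the silyloxy enoate and O-silylation of the ester dienolate give the 1-methoxy-1,3-bis(silyloxy)diene, the established second half of this diene preparation.

Step 11
Reactants: 11 (2R,3R)-2-[2,5-bis(tert-butyldimethylsilyloxy)phenyl]-3-(tert-butyldimethylsilyloxy)-5-(phenylsulfinyl)-2,3-dihydro-4H-pyran-4-one; 20 1,2-dimethoxy-7-methyl-1,3-bis(trimethylsilyloxy)octa-1,3,6-triene
Product: 23 (2R,3R)-2-[2,5-bis(tert-butyldimethylsilyloxy)phenyl]-3-(tert-butyldimethylsilyloxy)-5,7-dihydroxy-6-methoxy-8-(3-methylbut-2-enyl)chroman-4-one, via sulfinyl cycloadduct 21 (not isolated), via dienyl ketal 22 (not isolated)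
Conditions: 20 (3 equiv), toluene, 0 → 70 °C; then citric acid, MeOH/THF, 0 °C
Reagents that add atoms: none
Why: Proposed new method: the [4+2] addition of a 1-alkoxy-1,3-bis(silyloxy)diene to a 5-sulfinyl-2,3-dihydropyran-4-one is untested; its closest relatives are the cycloaddition–aromatisation of such dienes with haloquinones and the domino cycloaddition/sulfoxide elimination of sulfinylquinones and vinyl sulfoxides used as alkyne equivalents. The nucleophilic diene terminus (future C8) bonds to C8a and the ketene acetal carbon (future C5) bonds to C4a, either in one asynchronous [4+2] step or as Mukaiyama–Michael addition followed by 6-(enolexo)-exo-trig closure of the sulfinyl silyl enol ether onto the silylated ester, and either way ring A is closed as cycloadduct 21. Suprafacial addition leaves the C8a hydrogen cis to sulfur, so thermal syn-elimination of benzenesulfenic acid through a five-membered cyclic transition state should restore C4a=C8a (22); the silyl methyl ketal at C5 then collapses with loss of methanol, the C8 hydrogen tautomerises to give the arene, and the mild acid work-up removes the two trimethylsilyl groups. No new stereocentre survives (C4a, C5, C8 and C8a all become trigonal), and C2 and C3 are untouched because the medium is neutral and no enolate of ring C forms. The selectivity needed is regiochemical and is secured by the two acceptor groups (C4=O and S=O) both sitting on C4a, which makes C8a the only electrophilic carbon; the O1–C8a bond is kept because C4a bears no hydrogen, so no retro-oxa-Michael opening is open to it before the sulfoxide leaves.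

Step 12
Reactants: 23 (2R,3R)-2-[2,5-bis(tert-butyldimethylsilyloxy)phenyl]-3-(tert-butyldimethylsilyloxy)-5,7-dihydroxy-6-methoxy-8-(3-methylbut-2-enyl)chroman-4-one
Product: 24 (2R,3R)-2-(2,5-dihydroxyphenyl)-3,5,7-trihydroxy-6-methoxy-8-(3-methylbut-2-enyl)chroman-4-one (CNP0287732.1)
Conditions: HF·pyridine, pyridine, THF, 0 °C → rt, argon
Reagents that add atoms: none
Why: Fluoride cleaves the two aryl silyl ethers and the secondary silyl ether in a buffered, slightly acidic medium in which no phenoxide forms, so the hydroquinone should not oxidise, C2 and C3 should not epimerise and the prenyl group should not cyclise onto the C7 hydroxyl.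

**Compound list**

1 | 2,5-dihydroxybenzaldehyde | O=Cc1cc(O)ccc1O | starting material
2 | 2,5-bis(tert-butyldimethylsilyloxy)benzaldehyde | O=Cc1cc(O[Si](C)(C)C(C)(C)C)ccc1O[Si](C)(C)C(C)(C)C | intermediate
3 | (E)-1-methoxy-3-(trimethylsilyloxy)buta-1,3-diene | CO/C=C/C(=C)O[Si](C)(C)C | starting material
4 | (S,E)-5-[2,5-bis(tert-butyldimethylsilyloxy)phenyl]-1-methoxy-5-(trimethylsilyloxy)pent-1-en-3-one | CO/C=C/C(=O)C[C@@H](c1cc(O[Si](C)(C)C(C)(C)C)ccc1O[Si](C)(C)C(C)(C)C)O[Si](C)(C)C | intermediate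
5 | (S)-2-[2,5-bis(tert-butyldimethylsilyloxy)phenyl]-2,3-dihydro-4H-pyran-4-one | O=C1C[C@@H](c2cc(O[Si](C)(C)C(C)(C)C)ccc2O[Si](C)(C)C(C)(C)C)OC=C1 | intermediate
6 | sodium (S)-2-[2,5-bis(tert-butyldimethylsilyloxy)phenyl]-2H-pyran-4-olate (C3 enolate of 5) | [Na+].[O-]C1=C[C@@H](c2cc(O[Si](C)(C)C(C)(C)C)ccc2O[Si](C)(C)C(C)(C)C)OC=C1 | intermediate
7 | (2R,3R)-2-[2,5-bis(tert-butyldimethylsilyloxy)phenyl]-3-hydroxy-2,3-dihydro-4H-pyran-4-one | O=C1[C@H](O)[C@@H](c2cc(O[Si](C)(C)C(C)(C)C)ccc2O[Si](C)(C)C(C)(C)C)OC=C1 | intermediate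
8 | (2R,3R)-2-[2,5-bis(tert-butyldimethylsilyloxy)phenyl]-3-(tert-butyldimethylsilyloxy)-2,3-dihydro-4H-pyran-4-one | O=C1[C@H](O[Si](C)(C)C(C)(C)C)[C@@H](c2cc(O[Si](C)(C)C(C)(C)C)ccc2O[Si](C)(C)C(C)(C)C)OC=C1 | intermediate
9 | (2R,3R)-2-[2,5-bis(tert-butyldimethylsilyloxy)phenyl]-3-(tert-butyldimethylsilyloxy)-6-chloro-5-(phenylthio)tetrahydro-4H-pyran-4-one (C5 and C6 not assigned) | O=C1[C@H](O[Si](C)(C)C(C)(C)C)[C@@H](c2cc(O[Si](C)(C)C(C)(C)C)ccc2O[Si](C)(C)C(C)(C)C)OC(Cl)C1Sc1ccccc1 | intermediate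
10 | (2R,3R)-2-[2,5-bis(tert-butyldimethylsilyloxy)phenyl]-3-(tert-butyldimethylsilyloxy)-5-(phenylthio)-2,3-dihydro-4H-pyran-4-one | O=C1[C@H](O[Si](C)(C)C(C)(C)C)[C@@H](c2cc(O[Si](C)(C)C(C)(C)C)ccc2O[Si](C)(C)C(C)(C)C)OC=C1Sc1ccccc1 | intermediate
11 | (2R,3R)-2-[2,5-bis(tert-butyldimethylsilyloxy)phenyl]-3-(tert-butyldimethylsilyloxy)-5-(phenylsulfinyl)-2,3-dihydro-4H-pyran-4-one (both epimers at sulfur) | O=C1[C@H](O[Si](C)(C)C(C)(C)C)[C@@H](c2cc(O[Si](C)(C)C(C)(C)C)ccc2O[Si](C)(C)C(C)(C)C)OC=C1S(=O)c1ccccc1 | intermediate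
12 | methyl methoxyacetate | COCC(=O)OC | starting material
13 | lithium enolate of methyl methoxyacetate | [Li+].[O-]C(OC)=COC | intermediate
14 | methyl 2-methoxy-3-oxobutanoate | COC(C(C)=O)C(=O)OC | intermediate
15 | 1-bromo-3-methylbut-2-ene (prenyl bromide) | CC(C)=CCBr | starting material
16 | dilithium dianion of methyl 2-methoxy-3-oxobutanoate | [Li+].[Li+].C=C([O-])C(OC)=C([O-])OC | intermediate
17 | methyl 2-methoxy-7-methyl-3-oxooct-6-enoate | COC(C(=O)CCC=C(C)C)C(=O)OC | intermediate
18 | methyl 2-methoxy-7-methyl-3-(trimethylsilyloxy)octa-2,6-dienoate (C2=C3 geometry not assigned) | COC(=O)C(OC)=C(CCC=C(C)C)O[Si](C)(C)C | intermediate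
19 | lithium 1,2-dimethoxy-7-methyl-3-(trimethylsilyloxy)octa-1,3,6-trien-1-olate | [Li+].[O-]C(OC)=C(OC)C(O[Si](C)(C)C)=CCC=C(C)C | intermediate
20 | 1,2-dimethoxy-7-methyl-1,3-bis(trimethylsilyloxy)octa-1,3,6-triene (alkene geometries not assigned) | COC(O[Si](C)(C)C)=C(OC)C(O[Si](C)(C)C)=CCC=C(C)C | intermediate
21 | (2R,3R)-2-[2,5-bis(tert-butyldimethylsilyloxy)phenyl]-3-(tert-butyldimethylsilyloxy)-5,6-dimethoxy-8-(3-methylbut-2-enyl)-4a-(phenylsulfinyl)-5,7-bis(trimethylsilyloxy)-2,3,4a,5,8,8a-hexahydro-4H-chromen-4-one (cis ring fusion; C4a, C5, C8, C8a not assigned) | O=C1[C@H](O[Si](C)(C)C(C)(C)C)[C@@H](c3cc(O[Si](C)(C)C(C)(C)C)ccc3O[Si](C)(C)C(C)(C)C)OC2C(CC=C(C)C)C(O[Si](C)(C)C)=C(OC)C(OC)(O[Si](C)(C)C)C12S(=O)c1ccccc1 | intermediate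
22 | (2R,3R)-2-[2,5-bis(tert-butyldimethylsilyloxy)phenyl]-3-(tert-butyldimethylsilyloxy)-5,6-dimethoxy-8-(3-methylbut-2-enyl)-5,7-bis(trimethylsilyloxy)-2,3,5,8-tetrahydro-4H-chromen-4-one (C5, C8 not assigned) | O=C1[C@H](O[Si](C)(C)C(C)(C)C)[C@@H](c3cc(O[Si](C)(C)C(C)(C)C)ccc3O[Si](C)(C)C(C)(C)C)OC2=C1C(OC)(O[Si](C)(C)C)C(OC)=C(O[Si](C)(C)C)C2CC=C(C)C | intermediate
23 | (2R,3R)-2-[2,5-bis(tert-butyldimethylsilyloxy)phenyl]-3-(tert-butyldimethylsilyloxy)-5,7-dihydroxy-6-methoxy-8-(3-methylbut-2-enyl)chroman-4-one | COc1c(O)c(CC=C(C)C)c2c(c1O)C(=O)[C@H](O[Si](C)(C)C(C)(C)C)[C@@H](c1cc(O[Si](C)(C)C(C)(C)C)ccc1O[Si](C)(C)C(C)(C)C)O2 | intermediate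
24 | (2R,3R)-2-(2,5-dihydroxyphenyl)-3,5,7-trihydroxy-6-methoxy-8-(3-methylbut-2-enyl)chroman-4-one | COc1c(O)c(CC=C(C)C)c2c(c1O)C(=O)[C@H](O)[C@@H](c1cc(O)ccc1O)O2 | target

**Step count**

Total: 12 steps. Longest linear sequence: 8 steps (steps 1–6, 11, 12); the diene branch (steps 7–10) joins at step 11.

**Steps most likely to fail**

Step 11 (new method). What may go wrong:
- the diene adds only once and stops at an open Michael adduct;
- the diene transfers silicon to the sulfinyl oxygen and starts a Pummerer-type pathway;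
- the adduct opens ring C, or loses silanol instead of methanol at C5, before or during aromatisation.

Fallback (known chemistry: ring A preformed with its oxygens already told apart, ring C closed last). It sets out from 1 and comes back at 24.
- Commercial 2-methoxyresorcinol is protected (MOMCl, iPr2NEt) as 2-methoxy-1,3-bis(methoxymethoxy)benzene F1.
- Sterically controlled C–H borylation at the only unhindered position ([Ir(OMe)(cod)]2, 4,4'-di-tert-butyl-2,2'-bipyridine, B2pin2) gives the aryl boronate 2-[4-methoxy-3,5-bis(methoxymethoxy)phenyl]-4,4,5,5-tetramethyl-1,3,2-dioxaborolane F2, and NaOH/H2O2 oxidises it to the symmetric phenol 4-methoxy-3,5-bis(methoxymethoxy)phenol F3.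
- ortho-C-Prenylation of its sodium phenoxide (NaH, toluene, 15) gives 4-methoxy-3,5-bis(methoxymethoxy)-2-(3-methylbut-2-enyl)phenol F4; the two ortho positions are equivalent.
- Chelation-directed ortho-acetylation of the bromomagnesium phenoxide (EtMgBr, then AcCl, toluene) at the one remaining ortho position gives 1-[2-hydroxy-5-methoxy-4,6-bis(methoxymethoxy)-3-(3-methylbut-2-enyl)phenyl]ethanone F5. Its single free hydroxyl, flanked by prenyl and acetyl, is the future O1, so the direction of ring C closure is fixed by construction.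
- Allylation (allyl bromide, K2CO3, acetone) gives the allyl ether 1-[2-(allyloxy)-5-methoxy-4,6-bis(methoxymethoxy)-3-(3-methylbut-2-enyl)phenyl]ethanone F6.
- Aldehyde 1 is protected (MOMCl, iPr2NEt) as 2,5-bis(methoxymethoxy)benzaldehyde F7, and Claisen–Schmidt condensation of F6 with F7 (KOH, EtOH) gives the chalcone (E)-1-[2-(allyloxy)-5-methoxy-4,6-bis(methoxymethoxy)-3-(3-methylbut-2-enyl)phenyl]-3-[2,5-bis(methoxymethoxy)phenyl]prop-2-en-1-one F8.
- Juliá–Colonna epoxidation (poly-L-leucine, urea–H2O2, DBU), a nucleophilic epoxidation that leaves the allyl and prenyl double bonds alone, gives the (2R,3S)-epoxy ketone of the chalcone F9.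
- Deallylation (Pd(PPh3)4, morpholine) frees the 2'-hydroxy epoxy ketone F10. Mild acid (camphorsulfonic acid, CH2Cl2, 0 °C) opens the epoxide at the benzylic carbon with inversion (6-endo) to the (2R,3R)-dihydroflavonol tetrakis-MOM ether F11.
- HCl in MeOH removes the four MOM groups to give 24.

Step 3. What may go wrong: oxygen transfer with poor facial selectivity, or β-elimination of the ring oxygen from the metal enolate, which opens ring C and erodes C2. Fallback (no metal enolate), setting out from 5 and coming back at 8: soft enolisation (TBSOTf, Et3N, CH2Cl2, −78 °C) gives the silyl dienol ether (S)-2-[2,5-bis(tert-butyldimethylsilyloxy)phenyl]-4-(tert-butyldimethylsilyloxy)-2H-pyran F12. Dimethyldioxirane (acetone, −78 °C) epoxidises its electron-rich C3=C4 bond on the face away from the aryl group to the silyloxy epoxide F13. On warming this rearranges with 1,4-silyl migration (Rubottom oxidation) directly to 8, so step 4 is not needed.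

Step 2. What may go wrong: low enantioselectivity because the bulky ortho-silyloxy group disturbs binding of the aldehyde to the titanium catalyst. Fallback (stoichiometric chiral reagent instead of catalyst), setting out from 2 and coming back at 5: diisopinocampheylboron enolate aldol reaction of (E)-4-methoxybut-3-en-2-one with 2 (Ipc2BCl of the antipode that gives the S aldol, iPr2NEt, Et2O, −78 °C; oxidative work-up) gives the β-hydroxy enone (S,E)-5-[2,5-bis(tert-butyldimethylsilyloxy)phenyl]-5-hydroxy-1-methoxypent-1-en-3-one F14, which TFA cyclises with loss of methanol to 5.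

**Further compounds**

F1 | step 11 | 2-methoxy-1,3-bis(methoxymethoxy)benzene | COCOc1cccc(OCOC)c1OC
F2 | step 11 | 2-[4-methoxy-3,5-bis(methoxymethoxy)phenyl]-4,4,5,5-tetramethyl-1,3,2-dioxaborolane | COCOc1cc(B2OC(C)(C)C(C)(C)O2)cc(OCOC)c1OC
F3 | step 11 | 4-methoxy-3,5-bis(methoxymethoxy)phenol | COCOc1cc(O)cc(OCOC)c1OC
F4 | step 11 | 4-methoxy-3,5-bis(methoxymethoxy)-2-(3-methylbut-2-enyl)phenol | COCOc1cc(O)c(CC=C(C)C)c(OCOC)c1OC
F5 | step 11 | 1-[2-hydroxy-5-methoxy-4,6-bis(methoxymethoxy)-3-(3-methylbut-2-enyl)phenyl]ethanone | CC(=O)c1c(O)c(CC=C(C)C)c(OCOC)c(OC)c1OCOC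
F6 | step 11 | 1-[2-(allyloxy)-5-methoxy-4,6-bis(methoxymethoxy)-3-(3-methylbut-2-enyl)phenyl]ethanone | CC(=O)c1c(OCC=C)c(CC=C(C)C)c(OCOC)c(OC)c1OCOC
F7 | step 11 | 2,5-bis(methoxymethoxy)benzaldehyde | COCOc1ccc(OCOC)c(C=O)c1
F8 | step 11 | (E)-1-[2-(allyloxy)-5-methoxy-4,6-bis(methoxymethoxy)-3-(3-methylbut-2-enyl)phenyl]-3-[2,5-bis(methoxymethoxy)phenyl]prop-2-en-1-one | O=C(/C=C/c1cc(OCOC)ccc1OCOC)c1c(OCC=C)c(CC=C(C)C)c(OCOC)c(OC)c1OCOC
F9 | step 11 | [2-(allyloxy)-5-methoxy-4,6-bis(methoxymethoxy)-3-(3-methylbut-2-enyl)phenyl][(2R,3S)-3-[2,5-bis(methoxymethoxy)phenyl]oxiran-2-yl]methanone | O=C([C@@H]1O[C@H]1c1cc(OCOC)ccc1OCOC)c1c(OCC=C)c(CC=C(C)C)c(OCOC)c(OC)c1OCOC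
F10 | step 11 | [(2R,3S)-3-[2,5-bis(methoxymethoxy)phenyl]oxiran-2-yl][2-hydroxy-5-methoxy-4,6-bis(methoxymethoxy)-3-(3-methylbut-2-enyl)phenyl]methanone | O=C([C@@H]1O[C@H]1c1cc(OCOC)ccc1OCOC)c1c(O)c(CC=C(C)C)c(OCOC)c(OC)c1OCOC
F11 | step 11 | (2R,3R)-2-[2,5-bis(methoxymethoxy)phenyl]-3-hydroxy-6-methoxy-5,7-bis(methoxymethoxy)-8-(3-methylbut-2-enyl)chroman-4-one | COc1c(OCOC)c(CC=C(C)C)c2c(c1OCOC)C(=O)[C@H](O)[C@@H](c1cc(OCOC)ccc1OCOC)O2
F12 | step 3 | (S)-2-[2,5-bis(tert-butyldimethylsilyloxy)phenyl]-4-(tert-butyldimethylsilyloxy)-2H-pyran | CC(C)(C)[Si](C)(C)OC1=C[C@@H](c2cc(O[Si](C)(C)C(C)(C)C)ccc2O[Si](C)(C)C(C)(C)C)OC=C1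
F13 | step 3 | 3,4-epoxide of F12, epoxide oxygen on the face opposite the C2 aryl group (2-[2,5-bis(tert-butyldimethylsilyloxy)phenyl]-4-(tert-butyldimethylsilyloxy)-3,4-epoxy-3,4-dihydro-2H-pyran) | O1C=C[C@]2(O[Si](C)(C)C(C)(C)C)O[C@@H]2[C@H]1c1cc(O[Si](C)(C)C(C)(C)C)ccc1O[Si](C)(C)C(C)(C)C
F14 | step 2 | (S,E)-5-[2,5-bis(tert-butyldimethylsilyloxy)phenyl]-5-hydroxy-1-methoxypent-1-en-3-one | CO/C=C/C(=O)C[C@@H](c1cc(O[Si](C)(C)C(C)(C)C)ccc1O[Si](C)(C)C(C)(C)C)O
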